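**Plan**

Numbering used throughout: ring C1 (ketone), C2 (bears CH2OAc), C3, C4 (carbinol), C5 and C6 (oxirane carbons); side chain C1' (carbinol) onward.
Retrosynthesis: C1'–OH goes back to a ketone, CH2OAc comes off C2 (Morita–Baylis–Hillman), C2=C3 goes back to CH2–CH2, and the oxirane goes back to the C5=C6 enone. The remaining 4-hydroxycyclohexenone is cut at C2–C3 and C4–C5 in one [4+2] step, and the chain at C1'–C5 (farnesal + a C4 enyne).
Forward: the chain is joined first (alkynylation of farnesal, trans reduction to the 2-silyloxy-1,3-diene C2=C1–C6=C5). The ring then closes by an intramolecular Diels–Alder reaction with a vinylboron unit carried on the C1' oxygen, and boron is oxidised to the C4 hydroxyl.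
Enabling feature: the C1' and C4 oxygens are 1,3 across C5, so an O–B bridge from C1' (five-membered ring C5–C1'–O–B–C4) can only put the boron-bearing carbon on C5 and the other vinyl carbon on C2.
Stereochemistry: a catalytic asymmetric alkynylation gives a temporary C1' carbinol, which sets C4 (S) in the cycloaddition. The C4 silyl ether sets the oxirane (C5, C6) by anti attack. The spent C1' centre is oxidised (step 6), and the free C4 hydroxyl finally directs the hydride that makes the 1'S carbinol.

Key step: step 4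

**Route**

Step 1
Reactants: 1 but-3-yn-2-one
Product: 2 2-(tert-butyldimethylsilyloxy)but-1-en-3-yne
Conditions: TBSOTf, iPr2NEt, Et2O, −78 °C to 0 °C
Reagents that add atoms: tert-butyldimethylsilyl triflate, CC(C)(C)[Si](C)(C)OS(=O)(=O)C(F)(F)F
Why: Soft enolisation of the methyl ketone by the silyl triflate and a hindered amine (silyl enol ether formation) should give the enol ether and keep the terminal alkyne C–H for step 2; no stereocentre is formed.

Step 2
Reactants: 2 2-(tert-butyldimethylsilyloxy)but-1-en-3-yne; 3 (2E,6E)-farnesal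
Product: 4 (5R,6E,10E)-2-(tert-butyldimethylsilyloxy)-7,11,15-trimethylhexadeca-1,6,10,14-tetraen-3-yn-5-ol
Conditions: Me2Zn, ProPhenol ligand (10 mol%, the enantiomer that sends the alkynyl group to the Si face of the aldehyde), Ph3PO, toluene, 4 °C; aq. NH4Cl
Reagents that add atoms: none
Why: Catalytic asymmetric alkynylation of an aldehyde: the alkynylzinc formed from 2 and Me2Zn should add 1,2 to the enal inside the chiral zinc alkoxide complex of the ligand, which selects the Si face and sets the temporary C1' carbinol (5R).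

Step 3
Reactants: 4 (5R)-propargylic alcohol
Product: 5 (3E,5S,6E,10E)-2-(tert-butyldimethylsilyloxy)-7,11,15-trimethylhexadeca-1,3,6,10,14-pentaen-5-ol
Conditions: NaAlH2(OCH2CH2OMe)2 (Red-Al), THF, 0 °C; aq. potassium sodium tartrate
Reagents that add atoms: none
Why: Alkoxide-directed trans-hydroalumination of the propargylic alcohol and protonolysis (Red-Al reduction) should give the E alkene and complete the 2-silyloxy-1,3-diene; C1' is untouched (the descriptor changes from R to S only because the reduced branch drops in priority).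

Step 4
Reactants: 5 (5S)-dienol; 6 dibutyl vinylboronate
Product: 9 (1S,2S)-4-(tert-butyldimethylsilyloxy)-2-[(1R,2E,6E)-1-hydroxy-3,7,11-trimethyldodeca-2,6,10-trienyl]cyclohex-3-en-1-ol, via mixed vinylboronate 7 (not isolated), via bicyclic boronate 8 (not isolated)
Conditions: 6 (1.5 equiv), 4 Å MS, BHT, toluene, rt then 120 °C (sealed tube); then Me3NO, 60 °C; aq. work-up
Reagents that add atoms: trimethylamine N-oxide, C[N+](C)(C)[O-]
Why: Transesterification hangs the vinylboron unit on the C1' oxygen (7), and the 2-silyloxydiene C2=C1–C6=C5 then adds to the vinyl group C3=C4 in a concerted thermal [4+2] cycloaddition that forms C2–C3 and C4–C5 at once; the closest known reaction type is the alkenylboronate-tethered intramolecular Diels–Alder reaction of 2,4-dienols followed by oxidation of the C–B bond. The cyclohexene closes by suprafacial [4+2] addition, and the temporary 1,2-oxaborolane (C5–C1'–O–B–C4) closes in the same event as a type 1 intramolecular cycloaddition with the tether exo to the diene. C4 is controlled by the C1' carbinol: the tether brings the vinyl group onto the diene face that carries the C1'–O bond while the side chain sits anti to the incoming dienophile, which should give C4 the S configuration from the 5S dienol (syn C1'/C4 diol). C5 is also formed (drawn trans-fused) but is erased in step 5, so both ring fusions converge. The step needs boron-bearing C4 on C5 and C3 on C2; this is secured by the three-atom tether and reinforced electronically, because the nucleophilic C2 terminus of the 2-silyloxydiene meets the carbon β to boron. Me3NO then replaces boron by hydroxyl with retention and releases the tether.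

Step 5
Reactants: 9 syn-diol silyl enol ether
Product: 10 (4S)-4-hydroxy-3-[(1R,2E,6E)-1-hydroxy-3,7,11-trimethyldodeca-2,6,10-trienyl]cyclohex-2-en-1-one
Conditions: Pd(OAc)2 (1.1 equiv), MeCN, rt
Reagents that add atoms: none
Why: Saegusa–Ito oxidation: the silyl enol ether hands C6 to divalent palladium and β-hydride elimination can only take the hydrogen on C5, so the C5=C6 enone should form regiospecifically and the expendable C5 stereocentre disappears.

Step 6
Reactants: 10 enone diol
Product: 11 (4S)-4-hydroxy-3-[(2E,6E)-3,7,11-trimethyldodeca-2,6,10-trienoyl]cyclohex-2-en-1-one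
Conditions: MnO2, CH2Cl2, rt
Reagents that add atoms: none
Why: Allylic alcohol oxidation: MnO2 should oxidise the doubly allylic C1' alcohol (next to the electron-rich C2'=C3' bond) much faster than the C4 alcohol next to the electron-poor enone, which removes the spent C1' centre and leaves C4–OH as the only hydroxyl.

Step 7
Reactants: 11 hydroxy enedione
Product: 12 (4S)-4-(triethylsilyloxy)-3-[(2E,6E)-3,7,11-trimethyldodeca-2,6,10-trienoyl]cyclohex-2-en-1-one
Conditions: Et3SiCl, imidazole, CH2Cl2, 0 °C
Reagents that add atoms: chlorotriethylsilane, CC[Si](Cl)(CC)CC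
Why: Silylation of the single free secondary alcohol; the silyl ether will shield the upper face of C5 in step 8.

Step 8
Reactants: 12 silyl ether enedione
Product: 13 (1R,5S,6S)-5-(triethylsilyloxy)-6-[(2E,6E)-3,7,11-trimethyldodeca-2,6,10-trienoyl]-7-oxabicyclo[4.1.0]heptan-2-one
Conditions: H2O2 (30% aq.), K2CO3, THF–MeOH, 0 °C
Reagents that add atoms: hydrogen peroxide, OO
Why: Weitz–Scheffer epoxidation: hydroperoxide adds reversibly to C6 of the doubly activated C5=C6 bond and the enolate should close the oxirane on the face opposite to the neighbouring C4 silyl ether, which sets C5 and C6 trans to C4–O; the β,β-disubstituted side-chain enone is far less electrophilic.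

Step 9
Reactants: 13 epoxy diketone
Product: 14 (1R,5S,6S)-5-(triethylsilyloxy)-6-[(2E,6E)-3,7,11-trimethyldodeca-2,6,10-trienoyl]-7-oxabicyclo[4.1.0]hept-3-en-2-one
Conditions: IBX, DMSO–toluene, 65 °C
Reagents that add atoms: none
Why: IBX dehydrogenation of a ketone through its enol: only C2 carries an enolisable hydrogen next to C1 (C6 is an oxirane carbon and the C1' ketone has no α-hydrogen), so the C2=C3 enone should form without touching C4.

Step 10
Reactants: 14 epoxy enone
Product: 15 (1R,5S,6S)-3-(hydroxymethyl)-5-(triethylsilyloxy)-6-[(2E,6E)-3,7,11-trimethyldodeca-2,6,10-trienoyl]-7-oxabicyclo[4.1.0]hept-3-en-2-one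
Conditions: aq. formaldehyde (37%), DMAP, THF, rt
Reagents that add atoms: formaldehyde, C=O
Why: Morita–Baylis–Hillman reaction: DMAP adds to C3, the C2 enolate attacks formaldehyde and DMAP is lost again, which puts CH2OH on C2; the β,β-disubstituted side-chain enone should not accept the amine.

Step 11
Reactants: 15 primary alcohol
Product: 16 [(1R,5S,6S)-2-oxo-5-(triethylsilyloxy)-6-[(2E,6E)-3,7,11-trimethyldodeca-2,6,10-trienoyl]-7-oxabicyclo[4.1.0]hept-3-en-3-yl]methyl acetate
Conditions: Ac2O, pyridine, DMAP (cat.), CH2Cl2, 0 °C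
Reagents that add atoms: acetic anhydride, CC(=O)OC(C)=O
Why: Acetylation of the only free (primary) alcohol.

Step 12
Reactants: 16 acetate
Product: 17 [(1R,5S,6R)-5-hydroxy-2-oxo-6-[(2E,6E)-3,7,11-trimethyldodeca-2,6,10-trienoyl]-7-oxabicyclo[4.1.0]hept-3-en-3-yl]methyl acetate
Conditions: HF·pyridine, pyridine, THF, 0 °C
Reagents that add atoms: none
Why: Fluoride cleavage of the triethylsilyl ether under buffered, weakly acidic conditions that should spare the oxirane, the allylic acetate and the β-hydroxy ketone (no base, so no retro-aldol opening of C4–C5).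

Step 13
Reactants: 17 β-hydroxy ketone
Product: 18 [(1R,5S,6R)-5-hydroxy-6-[(1S,2E,6E)-1-hydroxy-3,7,11-trimethyldodeca-2,6,10-trienyl]-2-oxo-7-oxabicyclo[4.1.0]hept-3-en-3-yl]methyl acetate (target)
Conditions: Me4NBH(OAc)3, MeCN–AcOH, −30 °C
Reagents that add atoms: none
Why: Evans–Saksena reduction: the C4 hydroxyl exchanges onto boron and delivers hydride intramolecularly to the β-keto group C1' through a chair transition state, which should give the anti 1,3-diol (1'S) with attack anti to the C5–O oxirane bond, while the C1 enone has no hydroxyl in reach and is left alone.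

**Compound list**

1 | but-3-yn-2-one | CC(=O)C#C | starting material
2 | 2-(tert-butyldimethylsilyloxy)but-1-en-3-yne | C=C(O[Si](C)(C)C(C)(C)C)C#C | intermediate
3 | (2E,6E)-farnesal | O=C/C=C(\C)CC/C=C(\C)CCC=C(C)C | starting material
4 | (5R,6E,10E)-2-(tert-butyldimethylsilyloxy)-7,11,15-trimethylhexadeca-1,6,10,14-tetraen-3-yn-5-ol | O[C@@H](C#CC(=C)O[Si](C)(C)C(C)(C)C)/C=C(\C)CC/C=C(\C)CCC=C(C)C | intermediate
5 | (3E,5S,6E,10E)-2-(tert-butyldimethylsilyloxy)-7,11,15-trimethylhexadeca-1,3,6,10,14-pentaen-5-ol | O[C@@H](/C=C/C(=C)O[Si](C)(C)C(C)(C)C)/C=C(\C)CC/C=C(\C)CCC=C(C)C | intermediate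
6 | dibutyl vinylboronate | C=CB(OCCCC)OCCCC | starting material
7 | mixed boronate: butyl vinylboronate ester on the carbinol oxygen of 5 | C=CB(OCCCC)O[C@@H](/C=C/C(=C)O[Si](C)(C)C(C)(C)C)/C=C(\C)CC/C=C(\C)CCC=C(C)C | intermediate
8 | bicyclic boronate: 2-butoxy-1,2-oxaborolane trans-fused to the 4-silyloxycyclohexene (boron on C4, side chain on the oxaborolane carbon C1') | CCCCOB1O[C@H](/C=C(\C)CC/C=C(\C)CCC=C(C)C)[C@H]2C=C(O[Si](C)(C)C(C)(C)C)CC[C@H]12 | intermediate
9 | (1S,2S)-4-(tert-butyldimethylsilyloxy)-2-[(1R,2E,6E)-1-hydroxy-3,7,11-trimethyldodeca-2,6,10-trienyl]cyclohex-3-en-1-ol (syn 1,3-diol) | O[C@H](/C=C(\C)CC/C=C(\C)CCC=C(C)C)[C@H]1C=C(O[Si](C)(C)C(C)(C)C)CC[C@@H]1O | intermediate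
10 | (4S)-4-hydroxy-3-[(1R,2E,6E)-1-hydroxy-3,7,11-trimethyldodeca-2,6,10-trienyl]cyclohex-2-en-1-one | O[C@H](/C=C(\C)CC/C=C(\C)CCC=C(C)C)C1=CC(=O)CC[C@@H]1O | intermediate
11 | (4S)-4-hydroxy-3-[(2E,6E)-3,7,11-trimethyldodeca-2,6,10-trienoyl]cyclohex-2-en-1-one | O=C(/C=C(\C)CC/C=C(\C)CCC=C(C)C)C1=CC(=O)CC[C@@H]1O | intermediate
12 | (4S)-4-(triethylsilyloxy)-3-[(2E,6E)-3,7,11-trimethyldodeca-2,6,10-trienoyl]cyclohex-2-en-1-one | O=C(/C=C(\C)CC/C=C(\C)CCC=C(C)C)C1=CC(=O)CC[C@@H]1O[Si](CC)(CC)CC | intermediate
13 | (1R,5S,6S)-5-(triethylsilyloxy)-6-[(2E,6E)-3,7,11-trimethyldodeca-2,6,10-trienoyl]-7-oxabicyclo[4.1.0]heptan-2-one (oxirane trans to the silyl ether) | O=C(/C=C(\C)CC/C=C(\C)CCC=C(C)C)[C@]12O[C@H]1C(=O)CC[C@@H]2O[Si](CC)(CC)CC | intermediate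
14 | (1R,5S,6S)-5-(triethylsilyloxy)-6-[(2E,6E)-3,7,11-trimethyldodeca-2,6,10-trienoyl]-7-oxabicyclo[4.1.0]hept-3-en-2-one | O=C(/C=C(\C)CC/C=C(\C)CCC=C(C)C)[C@]12O[C@H]1C(=O)C=C[C@@H]2O[Si](CC)(CC)CC | intermediate
15 | (1R,5S,6S)-3-(hydroxymethyl)-5-(triethylsilyloxy)-6-[(2E,6E)-3,7,11-trimethyldodeca-2,6,10-trienoyl]-7-oxabicyclo[4.1.0]hept-3-en-2-one | O=C(/C=C(\C)CC/C=C(\C)CCC=C(C)C)[C@]12O[C@H]1C(=O)C(CO)=C[C@@H]2O[Si](CC)(CC)CC | intermediate
16 | [(1R,5S,6S)-2-oxo-5-(triethylsilyloxy)-6-[(2E,6E)-3,7,11-trimethyldodeca-2,6,10-trienoyl]-7-oxabicyclo[4.1.0]hept-3-en-3-yl]methyl acetate | O=C(/C=C(\C)CC/C=C(\C)CCC=C(C)C)[C@]12O[C@H]1C(=O)C(COC(C)=O)=C[C@@H]2O[Si](CC)(CC)CC | intermediate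
17 | [(1R,5S,6R)-5-hydroxy-2-oxo-6-[(2E,6E)-3,7,11-trimethyldodeca-2,6,10-trienoyl]-7-oxabicyclo[4.1.0]hept-3-en-3-yl]methyl acetate | O=C(/C=C(\C)CC/C=C(\C)CCC=C(C)C)[C@]12O[C@H]1C(=O)C(COC(C)=O)=C[C@@H]2O | intermediate
18 | [(1R,5S,6R)-5-hydroxy-6-[(1S,2E,6E)-1-hydroxy-3,7,11-trimethyldodeca-2,6,10-trienyl]-2-oxo-7-oxabicyclo[4.1.0]hept-3-en-3-yl]methyl acetate | CC(=O)OCC1=C[C@H](O)[C@@]2([C@@H](O)/C=C(\C)CC/C=C(\C)CCC=C(C)C)O[C@H]2C1=O | target

**Totals**

Total step count: 13.
Longest linear sequence: 13 steps (1 to 18; 3 enters in step 2 and 6 in step 4).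

**Three steps most likely to fail**

1. Step 4. Facial control in the cycloaddition may be lost if the side chain does not stay anti to the dienophile; this gives the anti diol and, once C1' is oxidised in step 6, lowers the enantiopurity at C4. The doubly allylic boronate may also ionise or eliminate at the temperature needed before it cyclises.

2. Step 8. Peroxide may attack from the wrong face or at the side-chain enone; base may isomerise the C2'=C3' bond of the dienone or cleave the silyl ether. Fallback (cyclic template, epoxidation before the C1' oxidation): from 10, tBu2Si(OTf)2 and 2,6-lutidine should tie the syn diol into the di-tert-butylsilylene acetal F1, which holds both oxygens on the upper face and the side chain equatorial. Nucleophilic epoxidation (tBuOOH, DBU) can then only come from the lower face and gives the silylene epoxide F2. HF·pyridine frees the epoxy diol F3, and MnO2 oxidises only the allylic C1' alcohol to the epoxy diketone alcohol F4. Silylation as in step 7 comes back to the route at 13.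

3. Step 9. The epoxy diketone may decompose or be over-oxidised in hot IBX, and dehydrogenation may start on the side chain. Fallback (two-stage enol ether route): from 13, LiHMDS and Me3SiCl at −78 °C should give the trimethylsilyl enol ether F5. Saegusa–Ito oxidation with Pd(OAc)2 in MeCN comes back to the route at 14.

**Further compounds**

F1 | step 8 | di-tert-butylsilylene acetal of syn diol 10 | CC(C)(C)[Si]1(C(C)(C)C)O[C@H](/C=C(\C)CC/C=C(\C)CCC=C(C)C)C2=CC(=O)CC[C@@H]2O1
F2 | step 8 | silylene-protected epoxy ketone (oxirane on the face opposite to the silylene) | CC(C)(C)[Si]1(C(C)(C)C)O[C@H](/C=C(\C)CC/C=C(\C)CCC=C(C)C)[C@]23O[C@H]2C(=O)CC[C@@H]3O1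
F3 | step 8 | epoxy diol (C4 hydroxyl and temporary C1' carbinol free) | O[C@H](/C=C(\C)CC/C=C(\C)CCC=C(C)C)[C@]12O[C@H]1C(=O)CC[C@@H]2O
F4 | step 8 | epoxy diketone with free C4 hydroxyl (desilyl 13) | O=C(/C=C(\C)CC/C=C(\C)CCC=C(C)C)[C@]12O[C@H]1C(=O)CC[C@@H]2O
F5 | step 9 | trimethylsilyl enol ether of 13 (C1–OSiMe3, C1=C2) | O=C(/C=C(\C)CC/C=C(\C)CCC=C(C)C)[C@]12O[C@H]1C(O[Si](C)(C)C)=CC[C@@H]2O[Si](CC)(CC)CC
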